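**Plan**

- Cuts, in retrosynthetic order: the ring A aryl–propenol bond; the O1–C2 and C2–ring B bonds of dioxane 1; the O1–C2 and C2–ring C bonds of dioxane 2; the two aryl O4–C3 ether bonds.
- Forward: ring B glycerate ether (Mitsunobu, Dakin) → ring C Grignard addition → acid closure of dioxane 2 → lithiated ring B added to a ring A aryloxy aldehyde → acid closure of dioxane 1 → Stille propenol → desilylation.
- Enabling feature: the 4-hydroxyl of catechol ring C is para to benzylic C2 of dioxane 2, so the O1–C2 bond ionises reversibly (para-quinone methide) and C2 settles trans to C3.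
- Stereochemistry: C3 of dioxane 2 (R) comes from the (S)-glycerate by Mitsunobu inversion, and C3 of dioxane 1 (S) from the (R)-glycerate likewise. Each C2 is set trans to its C3 under acid; the E alkene comes from the stannane.

Key step: step 8

Assumption: both enantiomers of methyl 2,2-dimethyl-1,3-dioxolane-4-carboxylate, 5-bromo-2-hydroxybenzaldehyde, 4-bromocatechol and (E)-3-(tributylstannyl)prop-2-en-1-ol are taken as purchasable. The primary oxygen of each glycerate is kept as a TBDPS ether through both ring closures.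

Locants: in every 2,3-dihydro-1,4-benzodioxine below, C2 is the aryl-bearing benzylic carbon and C3 the CH2O-bearing carbon, so the benzo substituent sits at C7. TBS = tert-butyldimethylsilyl, TBDPS = tert-butyldiphenylsilyl, TMS = trimethylsilyl, MOM = methoxymethyl.

**Ring B, ring C and dioxane 2**

Step 1
Reactants: 1 methyl (S)-2,2-dimethyl-1,3-dioxolane-4-carboxylate
Product: 2 methyl (S)-2,3-dihydroxypropanoate
Conditions: Amberlyst 15 (H+ form), MeOH/H2O 9:1, rt
Reagents that add atoms: none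
Why: Acid-catalysed acetal hydrolysis removes the acetonide, while the methyl ester and the C2 stereocentre, which takes no part, stay intact.

Step 2
Reactants: 2 methyl (S)-2,3-dihydroxypropanoate
Product: 3 methyl (S)-3-(TBDPSO)-2-hydroxypropanoate
Conditions: TBDPSCl (1.05 equiv), imidazole, CH2Cl2, 0 °C
Reagents that add atoms: tert-butyl(chloro)diphenylsilane (TBDPSCl), CC(C)(C)[Si](Cl)(c1ccccc1)c1ccccc1
Why: Selective silylation of a primary alcohol, since the bulky silyl chloride reacts at the unhindered CH2OH far faster than at the secondary hydroxyl next to the ester.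

Step 3
Reactants: 3 methyl (S)-3-(TBDPSO)-2-hydroxypropanoate; 4 5-bromo-2-hydroxybenzaldehyde
Product: 5 methyl (R)-2-(4-bromo-2-formylphenoxy)-3-(TBDPSO)propanoate
Conditions: PPh3, DIAD, THF, 0 °C → rt
Reagents that add atoms: none
Why: Mitsunobu reaction, in which the acidic phenol para to bromine displaces the alkoxyphosphonium of the α-hydroxy ester in an SN2 step, so the carbinol carbon is inverted from S to R and this oxygen becomes O4 of dioxane 2.

Step 4
Reactants: 5 methyl (R)-2-(4-bromo-2-formylphenoxy)-3-(TBDPSO)propanoate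
Product: 7 methyl (R)-2-(4-bromo-2-hydroxyphenoxy)-3-(TBDPSO)propanoate, via aryl formate 6 (not isolated)
Conditions: mCPBA, CH2Cl2, rt; then Et3N (cat.), MeOH, 0 °C
Reagents that add atoms: meta-chloroperoxybenzoic acid (mCPBA), O=C(OO)c1cccc(Cl)c1
Why: Dakin-type Baeyer–Villiger oxidation, in which the ortho-alkoxyaryl group migrates to give formate 6, and mild methanolysis then frees the phenol without epimerising the α-aryloxy ester.

Step 5
Reactants: 7 methyl (R)-2-(4-bromo-2-hydroxyphenoxy)-3-(TBDPSO)propanoate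
Product: 8 (3R)-7-bromo-3-(TBDPSOCH2)-2,3-dihydro-1,4-benzodioxin-2-ol (lactol, both C2 anomers)
Conditions: i-Bu2AlH (2.4 equiv), CH2Cl2, −78 °C; aq. potassium sodium tartrate
Reagents that add atoms: none
Why: DIBAL-H half-reduction of an ester, in which the first equivalent forms the aluminium phenoxide and the second gives an aluminium hemiacetal stable at −78 °C, released on work-up as the six-membered lactol that shields the α-aryloxy aldehyde from epimerisation.

Step 6
Reactants: 9 4-bromobenzene-1,2-diol (4-bromocatechol)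
Product: 10 4-bromo-1,2-bis(trimethylsilyloxy)benzene
Conditions: (Me3Si)2NH, (NH4)2SO4 (cat.), 100 °C; distil
Reagents that add atoms: hexamethyldisilazane, C[Si](C)(C)N[Si](C)(C)C
Why: Silylation of phenols with hexamethyldisilazane gives the bis-TMS ether, a standard mask for a phenol that has to pass through Grignard formation.

Step 7
Reactants: 8 lactol; 10 4-bromo-1,2-bis(trimethylsilyloxy)benzene
Product: 13 (1RS,2R)-2-(4-bromo-2-hydroxyphenoxy)-3-(TBDPSO)-1-(3,4-dihydroxyphenyl)propan-1-ol (C1 epimer mixture), via Grignard reagent 11 (not isolated), via bis-TMS carbinol 12 (not isolated)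
Conditions: 10, Mg, THF, 40 °C (3.5 equiv of 11); 8, THF, 0 °C → rt; aq. NH4Cl; then MeOH, citric acid (cat.), rt
Reagents that add atoms: none
Why: Addition of a Grignard reagent to a lactol, in which one equivalent of 11 deprotonates the hemiacetal, a second attacks the open aldehyde, and the labile aryl TMS ethers are methanolysed on work-up; the new carbinol centre is left as an epimer mixture because step 8 erases it.

Step 8
Reactants: 13 (1RS,2R)-2-(4-bromo-2-hydroxyphenoxy)-3-(TBDPSO)-1-(3,4-dihydroxyphenyl)propan-1-ol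
Product: 15 4-[(2R,3R)-7-bromo-3-(TBDPSOCH2)-2,3-dihydro-1,4-benzodioxin-2-yl]benzene-1,2-diol, via ring C para-quinone methide 14 (not isolated)
Conditions: TsOH·H2O (0.2 equiv), MeCN (0.02 M), 40 °C, under argon
Reagents that add atoms: none
Why: Protonation of the benzylic hydroxyl and loss of water give the para-hydroxybenzyl cation of ring C, the O-protonated form of quinone methide 14, and the ring B phenol meta to bromine adds to its exocyclic carbon to form the O1–C2 bond. The closest known reaction type is the acid-catalysed cyclisation of 1-aryl-2-(2-hydroxyaryloxy)propanols through para-quinone methides to trans-2-aryl-1,4-benzodioxanes, formally an intramolecular oxa-Michael addition. Dioxane 2 closes in a 6-exo-trig mode. The new stereocentre C2 is controlled by the glycerate-derived C3: the ring C para hydroxyl keeps the O1–C2 bond ionisable, so closure is reversible and both C1 epimers of 13 should drain into the diequatorial trans (2R,3R) isomer. The step needs chemoselectivity for the ring B phenol and trans over cis selectivity; the first is secured by the six-membered fit of that phenol, with the primary oxygen capped as its TBDPS ether and the catechol hydroxyls unable to reach the cation, and the second by thermodynamic control. High dilution and exclusion of air hold back intermolecular trapping and catechol oxidation, and which ring B oxygen ends on C2 is already fixed by the O4–C3 bond made in step 3.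

Step 9
Reactants: 15 4-[(2R,3R)-7-bromo-3-(TBDPSOCH2)-2,3-dihydro-1,4-benzodioxin-2-yl]benzene-1,2-diol
Product: 16 (2R,3R)-7-bromo-2-[3,4-bis(TBSO)phenyl]-3-(TBDPSOCH2)-2,3-dihydro-1,4-benzodioxine
Conditions: TBSCl (2.5 equiv), imidazole, DMF, rt
Reagents that add atoms: tert-butyl(chloro)dimethylsilane (TBSCl), CC(C)(C)[Si](C)(C)Cl
Why: Standard silylation of phenols masks both catechol hydroxyls, the only acidic groups left, ahead of the bromine–lithium exchange.

**Ring A aldehyde**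

Step 10
Reactants: 17 methyl (R)-2,2-dimethyl-1,3-dioxolane-4-carboxylate
Product: 18 methyl (R)-2,3-dihydroxypropanoate
Conditions: Amberlyst 15 (H+ form), MeOH/H2O 9:1, rt
Reagents that add atoms: none
Why: Acid-catalysed acetal hydrolysis as in step 1, applied to the enantiomeric ester without touching its stereocentre.

Step 11
Reactants: 18 methyl (R)-2,3-dihydroxypropanoate
Product: 19 methyl (R)-3-(TBDPSO)-2-hydroxypropanoate
Conditions: TBDPSCl (1.05 equiv), imidazole, CH2Cl2, 0 °C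
Reagents that add atoms: tert-butyl(chloro)diphenylsilane (TBDPSCl), CC(C)(C)[Si](Cl)(c1ccccc1)c1ccccc1
Why: Selective silylation of the primary alcohol on steric grounds, as in step 2.

Step 12
Reactants: 19 methyl (R)-3-(TBDPSO)-2-hydroxypropanoate; 4 5-bromo-2-hydroxybenzaldehyde
Product: 20 methyl (S)-2-(4-bromo-2-formylphenoxy)-3-(TBDPSO)propanoate
Conditions: PPh3, DIAD, THF, 0 °C → rt
Reagents that add atoms: none
Why: Mitsunobu reaction with SN2 inversion turns the R alcohol into the S aryl ether, the future C3 of dioxane 1, and places the oxygen para to bromine on that carbon.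

Step 13
Reactants: 20 methyl (S)-2-(4-bromo-2-formylphenoxy)-3-(TBDPSO)propanoate
Product: 22 methyl (S)-2-(4-bromo-2-hydroxyphenoxy)-3-(TBDPSO)propanoate, via aryl formate 21 (not isolated)
Conditions: mCPBA, CH2Cl2, rt; then Et3N (cat.), MeOH, 0 °C
Reagents that add atoms: meta-chloroperoxybenzoic acid (mCPBA), O=C(OO)c1cccc(Cl)c1
Why: Dakin-type Baeyer–Villiger oxidation with aryl migration, followed by mild methanolysis of formate 21, as in step 4.

Step 14
Reactants: 22 methyl (S)-2-(4-bromo-2-hydroxyphenoxy)-3-(TBDPSO)propanoate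
Product: 23 methyl (S)-2-[4-bromo-2-(methoxymethoxy)phenoxy]-3-(TBDPSO)propanoate
Conditions: MOMCl, i-Pr2NEt, CH2Cl2, 0 °C → rt
Reagents that add atoms: chloromethyl methyl ether (MOMCl), COCCl
Why: O-Alkylation of the phenol with MOMCl under a hindered amine base gives an acetal that survives DIBAL-H and aryllithium but is cleaved by the acid that later closes dioxane 1.

Step 15
Reactants: 23 methyl (S)-2-[4-bromo-2-(methoxymethoxy)phenoxy]-3-(TBDPSO)propanoate
Product: 24 (S)-2-[4-bromo-2-(methoxymethoxy)phenoxy]-3-(TBDPSO)propanal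
Conditions: i-Bu2AlH (1.1 equiv), CH2Cl2, −78 °C; aq. potassium sodium tartrate; used crude
Reagents that add atoms: none
Why: DIBAL-H half-reduction of an α-alkoxy ester through a chelated tetrahedral intermediate that is stable at −78 °C, with the aldehyde used without chromatography to protect its α stereocentre.

**Union, dioxane 1 and end game**

Step 16
Reactants: 16 (2R,3R)-7-bromo-2-[3,4-bis(TBSO)phenyl]-3-(TBDPSOCH2)-2,3-dihydro-1,4-benzodioxine; 24 (S)-2-[4-bromo-2-(methoxymethoxy)phenoxy]-3-(TBDPSO)propanal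
Product: 26 (1RS,2S)-1-[(2R,3R)-2-[3,4-bis(TBSO)phenyl]-3-(TBDPSOCH2)-2,3-dihydro-1,4-benzodioxin-7-yl]-2-[4-bromo-2-(methoxymethoxy)phenoxy]-3-(TBDPSO)propan-1-ol (C1 epimer mixture), via aryllithium 25 (not isolated)
Conditions: 16, n-BuLi (1.0 equiv), THF, −78 °C; then 24 (1.2 equiv), −78 → −40 °C; aq. NH4Cl
Reagents that add atoms: none
Why: Bromine–lithium exchange followed by 1,2-addition of the aryllithium to the aldehyde, where exchange at −78 °C outruns attack on the silyl ethers and addition outruns exchange with the ring A bromide; the carbinol configuration is left open because step 17 ionises that carbon.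

Step 17
Reactants: 26 (1RS,2S)-1-[(2R,3R)-2-[3,4-bis(TBSO)phenyl]-3-(TBDPSOCH2)-2,3-dihydro-1,4-benzodioxin-7-yl]-2-[4-bromo-2-(methoxymethoxy)phenoxy]-3-(TBDPSO)propan-1-ol
Product: 28 (2S,3S)-7-bromo-2-[(2R,3R)-2-[3,4-bis(TBSO)phenyl]-3-(TBDPSOCH2)-2,3-dihydro-1,4-benzodioxin-7-yl]-3-(TBDPSOCH2)-2,3-dihydro-1,4-benzodioxine, via free phenol 27 (not isolated)
Conditions: TsOH·H2O (0.5 equiv), CH2Cl2/MeOH 4:1, rt; then solvent exchanged for toluene, 50 °C
Reagents that add atoms: none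
Why: Acid-catalysed acetal exchange with MeOH frees the ring A phenol, and the same acid ionises the benzylic alcohol to a cation stabilised by the para oxygen of ring B (O4 of dioxane 2), which the phenol traps in a 6-exo cationic etherification; the new C2 is set trans to the glycerate-derived C3 because the diequatorial isomer is favoured both kinetically and by acid equilibration, while TBDPS and aryl TBS ethers tolerate these conditions.

Step 18
Reactants: 28 (2S,3S)-7-bromo bis(benzodioxane); 29 (E)-3-(tributylstannyl)prop-2-en-1-ol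
Product: 30 (E)-3-[(2S,3S)-2-[(2R,3R)-2-[3,4-bis(TBSO)phenyl]-3-(TBDPSOCH2)-2,3-dihydro-1,4-benzodioxin-7-yl]-3-(TBDPSOCH2)-2,3-dihydro-1,4-benzodioxin-7-yl]prop-2-en-1-ol
Conditions: Pd(PPh3)4 (10 mol%), toluene, 100 °C
Reagents that add atoms: none
Why: Stille coupling, in which zerovalent palladium inserts into the aryl bromide and the alkenylstannane transfers its E-propenol unit with retention of geometry under neutral conditions that leave the aryl silyl ethers alone.

Step 19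
Reactants: 30 tetrasilylated target
Product: 31 4-[(2R,3R)-3-(hydroxymethyl)-7-[(2S,3S)-3-(hydroxymethyl)-7-[(E)-3-hydroxyprop-1-enyl]-2,3-dihydro-1,4-benzodioxin-2-yl]-2,3-dihydro-1,4-benzodioxin-2-yl]benzene-1,2-diol
Conditions: Bu4NF (6 equiv), AcOH (6 equiv), THF, 0 °C → rt
Reagents that add atoms: none
Why: Fluoride-mediated desilylation removes both aryl TBS and both primary TBDPS ethers, and the AcOH buffer keeps the catechol and the para-hydroxybenzylic ether of dioxane 2 away from basic conditions that could oxidise or reopen them.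

**Compound list**

1 | methyl (S)-2,2-dimethyl-1,3-dioxolane-4-carboxylate | COC(=O)[C@@H]1COC(C)(C)O1 | starting material
2 | methyl (S)-2,3-dihydroxypropanoate | COC(=O)[C@@H](O)CO | intermediate
3 | methyl (S)-3-(TBDPSO)-2-hydroxypropanoate | COC(=O)[C@@H](O)CO[Si](c1ccccc1)(c1ccccc1)C(C)(C)C | intermediate
4 | 5-bromo-2-hydroxybenzaldehyde | O=Cc1cc(Br)ccc1O | starting material
5 | methyl (R)-2-(4-bromo-2-formylphenoxy)-3-(TBDPSO)propanoate | COC(=O)[C@H](Oc1ccc(Br)cc1C=O)CO[Si](c1ccccc1)(c1ccccc1)C(C)(C)C | intermediate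
6 | methyl (R)-2-[4-bromo-2-(formyloxy)phenoxy]-3-(TBDPSO)propanoate | COC(=O)[C@H](Oc1ccc(Br)cc1OC=O)CO[Si](c1ccccc1)(c1ccccc1)C(C)(C)C | intermediate
7 | methyl (R)-2-(4-bromo-2-hydroxyphenoxy)-3-(TBDPSO)propanoate | COC(=O)[C@H](Oc1ccc(Br)cc1O)CO[Si](c1ccccc1)(c1ccccc1)C(C)(C)C | intermediate
8 | (3R)-7-bromo-3-(TBDPSOCH2)-2,3-dihydro-1,4-benzodioxin-2-ol, both C2 anomers | OC1Oc2cc(Br)ccc2O[C@@H]1CO[Si](c1ccccc1)(c1ccccc1)C(C)(C)C | intermediate
9 | 4-bromobenzene-1,2-diol | Oc1ccc(Br)cc1O | starting material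
10 | 4-bromo-1,2-bis(trimethylsilyloxy)benzene | C[Si](C)(C)Oc1ccc(Br)cc1O[Si](C)(C)C | intermediate
11 | [3,4-bis(trimethylsilyloxy)phenyl]magnesium bromide | C[Si](C)(C)Oc1ccc([Mg]Br)cc1O[Si](C)(C)C | intermediate
12 | (1RS,2R)-2-(4-bromo-2-hydroxyphenoxy)-3-(TBDPSO)-1-[3,4-bis(trimethylsilyloxy)phenyl]propan-1-ol | OC(c1ccc(O[Si](C)(C)C)c(O[Si](C)(C)C)c1)[C@@H](CO[Si](c1ccccc1)(c1ccccc1)C(C)(C)C)Oc1ccc(Br)cc1O | intermediate
13 | (1RS,2R)-2-(4-bromo-2-hydroxyphenoxy)-3-(TBDPSO)-1-(3,4-dihydroxyphenyl)propan-1-ol | OC(c1ccc(O)c(O)c1)[C@@H](CO[Si](c1ccccc1)(c1ccccc1)C(C)(C)C)Oc1ccc(Br)cc1O | intermediate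
14 | 4-[(2S)-2-(4-bromo-2-hydroxyphenoxy)-3-(TBDPSO)propylidene]-2-hydroxycyclohexa-2,5-dien-1-one | O=C1C=CC(=C[C@@H](CO[Si](c2ccccc2)(c2ccccc2)C(C)(C)C)Oc2ccc(Br)cc2O)C=C1O | intermediate
15 | 4-[(2R,3R)-7-bromo-3-(TBDPSOCH2)-2,3-dihydro-1,4-benzodioxin-2-yl]benzene-1,2-diol | Brc1ccc2c(c1)O[C@H](c1ccc(O)c(O)c1)[C@@H](CO[Si](c1ccccc1)(c1ccccc1)C(C)(C)C)O2 | intermediate
16 | (2R,3R)-7-bromo-2-[3,4-bis(TBSO)phenyl]-3-(TBDPSOCH2)-2,3-dihydro-1,4-benzodioxine | Brc1ccc2c(c1)O[C@H](c1ccc(O[Si](C)(C)C(C)(C)C)c(O[Si](C)(C)C(C)(C)C)c1)[C@@H](CO[Si](c1ccccc1)(c1ccccc1)C(C)(C)C)O2 | intermediate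
17 | methyl (R)-2,2-dimethyl-1,3-dioxolane-4-carboxylate | COC(=O)[C@H]1COC(C)(C)O1 | starting material
18 | methyl (R)-2,3-dihydroxypropanoate | COC(=O)[C@H](O)CO | intermediate
19 | methyl (R)-3-(TBDPSO)-2-hydroxypropanoate | COC(=O)[C@H](O)CO[Si](c1ccccc1)(c1ccccc1)C(C)(C)C | intermediate
20 | methyl (S)-2-(4-bromo-2-formylphenoxy)-3-(TBDPSO)propanoate | COC(=O)[C@@H](Oc1ccc(Br)cc1C=O)CO[Si](c1ccccc1)(c1ccccc1)C(C)(C)C | intermediate
21 | methyl (S)-2-[4-bromo-2-(formyloxy)phenoxy]-3-(TBDPSO)propanoate | COC(=O)[C@@H](Oc1ccc(Br)cc1OC=O)CO[Si](c1ccccc1)(c1ccccc1)C(C)(C)C | intermediate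
22 | methyl (S)-2-(4-bromo-2-hydroxyphenoxy)-3-(TBDPSO)propanoate | COC(=O)[C@@H](Oc1ccc(Br)cc1O)CO[Si](c1ccccc1)(c1ccccc1)C(C)(C)C | intermediate
23 | methyl (S)-2-[4-bromo-2-(methoxymethoxy)phenoxy]-3-(TBDPSO)propanoate | COC(=O)[C@@H](Oc1ccc(Br)cc1OCOC)CO[Si](c1ccccc1)(c1ccccc1)C(C)(C)C | intermediate
24 | (S)-2-[4-bromo-2-(methoxymethoxy)phenoxy]-3-(TBDPSO)propanal | O=C[C@@H](Oc1ccc(Br)cc1OCOC)CO[Si](c1ccccc1)(c1ccccc1)C(C)(C)C | intermediate
25 | [(2R,3R)-2-[3,4-bis(TBSO)phenyl]-3-(TBDPSOCH2)-2,3-dihydro-1,4-benzodioxin-7-yl]lithium | [Li]c1ccc2c(c1)O[C@H](c1ccc(O[Si](C)(C)C(C)(C)C)c(O[Si](C)(C)C(C)(C)C)c1)[C@@H](CO[Si](c1ccccc1)(c1ccccc1)C(C)(C)C)O2 | intermediate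
26 | (1RS,2S)-1-[(2R,3R)-2-[3,4-bis(TBSO)phenyl]-3-(TBDPSOCH2)-2,3-dihydro-1,4-benzodioxin-7-yl]-2-[4-bromo-2-(methoxymethoxy)phenoxy]-3-(TBDPSO)propan-1-ol | OC(c1ccc2c(c1)O[C@H](c1ccc(O[Si](C)(C)C(C)(C)C)c(O[Si](C)(C)C(C)(C)C)c1)[C@@H](CO[Si](c1ccccc1)(c1ccccc1)C(C)(C)C)O2)[C@H](CO[Si](c1ccccc1)(c1ccccc1)C(C)(C)C)Oc1ccc(Br)cc1OCOC | intermediate
27 | (1RS,2S)-1-[(2R,3R)-2-[3,4-bis(TBSO)phenyl]-3-(TBDPSOCH2)-2,3-dihydro-1,4-benzodioxin-7-yl]-2-(4-bromo-2-hydroxyphenoxy)-3-(TBDPSO)propan-1-ol | OC(c1ccc2c(c1)O[C@H](c1ccc(O[Si](C)(C)C(C)(C)C)c(O[Si](C)(C)C(C)(C)C)c1)[C@@H](CO[Si](c1ccccc1)(c1ccccc1)C(C)(C)C)O2)[C@H](CO[Si](c1ccccc1)(c1ccccc1)C(C)(C)C)Oc1ccc(Br)cc1O | intermediate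
28 | (2S,3S)-7-bromo-2-[(2R,3R)-2-[3,4-bis(TBSO)phenyl]-3-(TBDPSOCH2)-2,3-dihydro-1,4-benzodioxin-7-yl]-3-(TBDPSOCH2)-2,3-dihydro-1,4-benzodioxine | Brc1ccc2c(c1)O[C@@H](c1ccc3c(c1)O[C@H](c1ccc(O[Si](C)(C)C(C)(C)C)c(O[Si](C)(C)C(C)(C)C)c1)[C@@H](CO[Si](c1ccccc1)(c1ccccc1)C(C)(C)C)O3)[C@H](CO[Si](c1ccccc1)(c1ccccc1)C(C)(C)C)O2 | intermediate
29 | (E)-3-(tributylstannyl)prop-2-en-1-ol | CCCC[Sn](CCCC)(CCCC)/C=C/CO | starting material
30 | (E)-3-[(2S,3S)-2-[(2R,3R)-2-[3,4-bis(TBSO)phenyl]-3-(TBDPSOCH2)-2,3-dihydro-1,4-benzodioxin-7-yl]-3-(TBDPSOCH2)-2,3-dihydro-1,4-benzodioxin-7-yl]prop-2-en-1-ol | OC/C=C/c1ccc2c(c1)O[C@@H](c1ccc3c(c1)O[C@H](c1ccc(O[Si](C)(C)C(C)(C)C)c(O[Si](C)(C)C(C)(C)C)c1)[C@@H](CO[Si](c1ccccc1)(c1ccccc1)C(C)(C)C)O3)[C@H](CO[Si](c1ccccc1)(c1ccccc1)C(C)(C)C)O2 | intermediate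
31 | 4-[(2R,3R)-3-(hydroxymethyl)-7-[(2S,3S)-3-(hydroxymethyl)-7-[(E)-3-hydroxyprop-1-enyl]-2,3-dihydro-1,4-benzodioxin-2-yl]-2,3-dihydro-1,4-benzodioxin-2-yl]benzene-1,2-diol | OC/C=C/c1ccc2c(c1)O[C@@H](c1ccc3c(c1)O[C@H](c1ccc(O)c(O)c1)[C@@H](CO)O3)[C@H](CO)O2 | target

**Count and risks**

Total steps: 19. Longest linear sequence: 12 steps (steps 1–5, 7–9 and 16–19, from compound 1).

Step 8 (key step). The quinone methide may be trapped by the catechol ring or a hydroxyl of a second molecule, giving oligomers. The cation may also lose the proton on the neighbouring carbon, giving an enol ether and erasing the glycerate stereocentre, and the free catechol may oxidise in air. The fallback keeps ring C silylated and closes the ring through a para-silyloxybenzyl cation. Compound 9 is silylated with TBSCl and imidazole to 4-bromo-1,2-bis(tert-butyldimethylsilyloxy)benzene F1. Its Grignard reagent [3,4-bis(tert-butyldimethylsilyloxy)phenyl]magnesium bromide F2 is added to lactol 8 to give (1RS,2R)-2-(4-bromo-2-hydroxyphenoxy)-3-(TBDPSO)-1-[3,4-bis(TBSO)phenyl]propan-1-ol F3. Catalytic TsOH in toluene then closes F3 onto the ring B phenol. The fallback sets out from 8 (with 9) and comes back to the route at 16.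

Step 17. The acid may strip silyl ethers before the acetal is cleaved. The benzylic or methoxymethyl cation may alkylate an electron-rich ring, or closure may stall at the benzylic methyl ether. The fallback separates unmasking from closure by using an allyl ether. Phenol 22 is alkylated with allyl bromide and K2CO3 in acetone to methyl (S)-2-[2-(allyloxy)-4-bromophenoxy]-3-(TBDPSO)propanoate F4. Reduction with i-Bu2AlH at −78 °C gives (S)-2-[2-(allyloxy)-4-bromophenoxy]-3-(TBDPSO)propanal F5. Addition of aryllithium 25 gives the allyl-protected carbinol F6. Pd(PPh3)4 with morpholine in THF at rt removes the allyl group under neutral conditions to give 27, now isolated. Catalytic camphorsulfonic acid in CH2Cl2 then closes dioxane 1. The fallback sets out from 22 and comes back to the route at 28.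

Step 7. The magnesium lactolate may open too slowly, the exposed α-aryloxy aldehyde may enolise and epimerise before addition, or the TMS ethers may be lost during Grignard formation. The fallback uses a protected open-chain aldehyde. Phenol 7 is silylated with TBSCl and imidazole to methyl (R)-2-[4-bromo-2-(TBSO)phenoxy]-3-(TBDPSO)propanoate F7. Reduction with i-Bu2AlH at −78 °C gives (R)-2-[4-bromo-2-(TBSO)phenoxy]-3-(TBDPSO)propanal F8. Addition of Grignard reagent 11 (1.3 equiv) gives (1RS,2R)-2-[4-bromo-2-(TBSO)phenoxy]-3-(TBDPSO)-1-[3,4-bis(trimethylsilyloxy)phenyl]propan-1-ol F9. KHF2 in MeOH at rt then cleaves the three aryl silyl ethers and leaves the primary TBDPS ether. The fallback sets out from 7 and comes back to the route at 13.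

**Further compounds**

F1 | step 8 | 4-bromo-1,2-bis(tert-butyldimethylsilyloxy)benzene | CC(C)(C)[Si](C)(C)Oc1ccc(Br)cc1O[Si](C)(C)C(C)(C)C
F2 | step 8 | [3,4-bis(tert-butyldimethylsilyloxy)phenyl]magnesium bromide | CC(C)(C)[Si](C)(C)Oc1ccc([Mg]Br)cc1O[Si](C)(C)C(C)(C)C
F3 | step 8 | (1RS,2R)-2-(4-bromo-2-hydroxyphenoxy)-3-(TBDPSO)-1-[3,4-bis(TBSO)phenyl]propan-1-ol | OC(c1ccc(O[Si](C)(C)C(C)(C)C)c(O[Si](C)(C)C(C)(C)C)c1)[C@@H](CO[Si](c1ccccc1)(c1ccccc1)C(C)(C)C)Oc1ccc(Br)cc1O
F4 | step 17 | methyl (S)-2-[2-(allyloxy)-4-bromophenoxy]-3-(TBDPSO)propanoate | COC(=O)[C@@H](Oc1ccc(Br)cc1OCC=C)CO[Si](c1ccccc1)(c1ccccc1)C(C)(C)C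
F5 | step 17 | (S)-2-[2-(allyloxy)-4-bromophenoxy]-3-(TBDPSO)propanal | O=C[C@@H](Oc1ccc(Br)cc1OCC=C)CO[Si](c1ccccc1)(c1ccccc1)C(C)(C)C
F6 | step 17 | (1RS,2S)-1-[(2R,3R)-2-[3,4-bis(TBSO)phenyl]-3-(TBDPSOCH2)-2,3-dihydro-1,4-benzodioxin-7-yl]-2-[2-(allyloxy)-4-bromophenoxy]-3-(TBDPSO)propan-1-ol | OC(c1ccc2c(c1)O[C@H](c1ccc(O[Si](C)(C)C(C)(C)C)c(O[Si](C)(C)C(C)(C)C)c1)[C@@H](CO[Si](c1ccccc1)(c1ccccc1)C(C)(C)C)O2)[C@H](CO[Si](c1ccccc1)(c1ccccc1)C(C)(C)C)Oc1ccc(Br)cc1OCC=C
F7 | step 7 | methyl (R)-2-[4-bromo-2-(TBSO)phenoxy]-3-(TBDPSO)propanoate | COC(=O)[C@H](Oc1ccc(Br)cc1O[Si](C)(C)C(C)(C)C)CO[Si](c1ccccc1)(c1ccccc1)C(C)(C)C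
F8 | step 7 | (R)-2-[4-bromo-2-(TBSO)phenoxy]-3-(TBDPSO)propanal | O=C[C@H](Oc1ccc(Br)cc1O[Si](C)(C)C(C)(C)C)CO[Si](c1ccccc1)(c1ccccc1)C(C)(C)C
F9 | step 7 | (1RS,2R)-2-[4-bromo-2-(TBSO)phenoxy]-3-(TBDPSO)-1-[3,4-bis(trimethylsilyloxy)phenyl]propan-1-ol | OC(c1ccc(O[Si](C)(C)C)c(O[Si](C)(C)C)c1)[C@@H](CO[Si](c1ccccc1)(c1ccccc1)C(C)(C)C)Oc1ccc(Br)cc1O[Si](C)(C)C(C)(C)C
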